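(The runs come from a simulation with made-up constants, noise included.)

Links are the product asked for, yet in the east run they stand at 17.8 % when 48.6 % of the first end groups are lost.

| flask | first end groups | second end groups | temperature | remark | time |
|---|---|---|---|---|---|
| east | 0.80 M | 1.2 M | 25 °C | run made earlier |  |
| ochre | 0.80 M | 0.816 M |  | at 25 °C until 6.0 min, from then on at 55 °C | 12 min |
| blue | 0.80 M | 0.816 M |  | at 55 °C throughout | 40 min |

east run (percent of the first end groups charged)

| time / s | links / % | first end groups / % |
|---|---|---|
| 10.0 | 3.5 | 91.2 |
| 15.0 | 5.0 | 87.0 |
| 25.0 | 8.2 | 79.1 |
| 40.0 | 11.3 | 70.6 |
| 60.0 | 15.6 | 59.5 |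
| 80.0 | 17.8 | 51.4 |

(readings scatter by 1 percentage point)

* the flask that ends with the higher amount of links, in percent of the first end groups charged, or "neither" when 2 percentage points or less lies between them (ochre / blue / neither)
* final links, as a percentage of the first end groups charged, in ochre
* final links, as a percentage of the first end groups charged, in blue

- the earlier runs do not show what temperature does; that part of a forecast is a guess

1. Read the split. In the east run, links are 0.392 of the first end groups lost up to 25.0 s, and a lower 0.347 of those lost after it. These are readings with their scatter. Assume that link making needs second end groups, that the other loss does not depend on them, and that each first end group lost takes one second end group with it.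

2. Reckon the link preference 0.575 M⁻¹: links made per first end group otherwise lost, divided by the average second end groups present. This is a selectivity factor.

3. Ask for the end state. Ochre and blue both hold 0.816 M of second end groups against 0.80 M of first end groups, a margin of 0.0160 M. Keep the preference constant: links made per first end group otherwise lost are the preference times the second end groups present, so on these assumptions that ratio falls from 0.469 at the start to 0.00920 once the loss equals the charge of first end groups. Add it up, with p the link preference:

links = amount lost − ln[(1 + p × start)/(1 + p × end)]/p

Here start and end are the second end groups. This gives 18.3 % of the first end groups charged.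

4. Ask how fast. East first end groups halve in about 83.3 s. Ochre's 6.0 min at 25 °C is longer than that, so expect about 18.3 % in ochre. Blue is hot throughout, and the runs do not show what heat does, so guess the same for blue and answer neither.

5. The forecast said neither, with 28 % (23 % to 37 %) for ochre and 28 % (16 % to 42 %) for blue, higher than this reckoning: “Ochre is about 93% consumed before heating, so its result is essentially the 25 °C one”.

Ochre ends with 13.6 % of links and blue with 1.36 %, so the answer is ochre.

    first end groups + second end groups ⇌ links (K = 57.0 M⁻¹, k = 0.200 M⁻¹ min⁻¹, Ea = 53.0 kJ mol⁻¹, ΔH = −9.00 kJ mol⁻¹)
    first end groups + second end groups → rings, rate k2*[first end groups] as long as [second end groups] is above zero (k = 0.310 min⁻¹, Ea = 78.0 kJ mol⁻¹)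
    links → over-reaction product (k = 1.50 × 10⁻⁴ min⁻¹, Ea = 112 kJ mol⁻¹)
    second end groups → decomposed reagent (k = 0.0500 min⁻¹, Ea = 90.0 kJ mol⁻¹)
    (constants at 25 °C)

Ochre holds 17.7 % of links at 6.00 min, when second end groups stand at 3.54 % of their charge; at 12.0 min they stand at 0 %. The link preference gave 18.3 %, near the ochre figure at the change of temperature, and the ochre end lies 4.7 percentage points below the reckoning.

Take blue with 0.20 M of second end groups. The link preference gives 1.34 % of links, and one-for-one use leaves 75.0 % of the first end groups. That flask gives 0.103 % of links, with 75.8 % of first end groups left.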